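**Retrosynthetic overview**
1. Kuraridin ⇒ acid removal of four MOM ethers from a tetra-MOM chalcone (last step).
2. Enone C=C ⇒ Claisen–Schmidt condensation of a lavandulylated A-ring acetophenone with 2,4-bis(methoxymethoxy)benzaldehyde.
3. Key bond, aryl C3'–CH2(lavandulyl) ⇒ blue-light Ni/Ir deoxygenative cross-coupling of a 3'-iodo A-ring acetophenone with free (S)-lavandulol, the purchased source of the only stereocentre.
4. Aryl iodide ⇒ chelation-directed C3' iodination of commercial 2',4'-dihydroxy-6'-methoxyacetophenone, then bis-MOM protection.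
5. Ring order: no ring is built. Both benzene rings are bought intact; ring A is decorated (I, then lavandulyl) and then joined to ring B through the enone.

Assumption: enantiopure (S)-(+)-lavandulol is taken as a purchasable terpene alcohol. It is the enantiomer that gives the (R)-lavandulyl arene, because CH2OH outranks isopropenyl in the alcohol but CH2Ar does not in the product (descriptor changes, geometry does not).

**Step 1**
Reactants: 1, 2',4'-dihydroxy-6'-methoxyacetophenone
Product: 2, 1-(2,4-dihydroxy-3-iodo-6-methoxyphenyl)ethan-1-one
Conditions: I2 (0.4 equiv), HIO3 (0.2 equiv), EtOH–H2O, 35 °C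
Reagents that add atoms: iodine, II; iodic acid, O=I(=O)O
Why: Electrophilic aromatic iodination goes ortho to the carbonyl-chelated 2'-OH (bond fixation of the H-bonded C2'=C3' unit, as resacetophenone gives its 3-iodide), placing iodine between the two hydroxyls; sub-stoichiometric I2/HIO3 limits di-iodination.

**Step 2**
Reactants: 2, 1-(2,4-dihydroxy-3-iodo-6-methoxyphenyl)ethan-1-one
Product: 3, 1-[3-iodo-6-methoxy-2,4-bis(methoxymethoxy)phenyl]ethan-1-one
Conditions: NaH (2.3 equiv), MOMCl (2.6 equiv), DMF, 0 °C → rt
Reagents that add atoms: chloromethyl methyl ether (MOMCl), COCCl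
Why: Williamson-type O-alkylation of both phenoxides to MOM acetals (NaH is needed for the chelated, iodine-flanked 2'-OH) removes the acidic O–H groups before the Ni/photoredox and aldol steps.

**Step 3 (key step)**
Reactants: 3, 1-[3-iodo-6-methoxy-2,4-bis(methoxymethoxy)phenyl]ethan-1-one; 4, (S)-(+)-lavandulol [(2S)-5-methyl-2-(prop-1-en-2-yl)hex-4-en-1-ol]
Product: 5, 1-[6-methoxy-2,4-bis(methoxymethoxy)-3-[(2R)-5-methyl-2-(prop-1-en-2-yl)hex-4-en-1-yl]phenyl]ethan-1-one
Conditions: 4 (1.0 equiv), 5,7-di-tert-butyl-3-phenylbenzoxazolium BF4 (1.1 equiv), pyridine, MTBE, rt, 15 min; then 3 (1.3 equiv), NiBr2·dtbbpy (10 mol%), [Ir(ppy)2(dtbbpy)]PF6 (2 mol%), quinuclidine (1.5 equiv), MTBE–DMA, 450 nm LEDs, rt, degassed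
Reagents that add atoms: none (all new atoms come from reactant 4)
Why: Proposed new method: NHC-mediated deoxygenative Ni/Ir metallaphotoredox arylation has not, to my knowledge, been shown on a pentasubstituted aryl iodide flanked by two ortho acetal ethers, nor with a 2-alkenyl homoallylic alcohol whose radical is a 1,2-vinyl-shift clock beside a stereocentre; excited Ir(III) oxidises the in-situ benzoxazoline adduct of 4, deprotonation and β-scission release the primary lavandulyl radical, Ni(0) inserts into the weak C–I bond of 3 (helped by the flanking MOM oxygens as hemilabile donors), Ar–Ni(II) captures the radical an estimated 10–100 times faster than the 3-exo/vinyl-shift rearrangement, and Ar–Ni(III)–alkyl reductively eliminates the C3'–CH2 bond; the C2 stereocentre is one carbon away, never becomes a radical or anion, and is carried over unchanged; closest known reaction type: deoxygenative arylation of NHC-activated alcohols with aryl bromides and Ni/photoredox cross-electrophile coupling.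

**Step 4**
Reactants: 6, 2,4-dihydroxybenzaldehyde
Product: 7, 2,4-bis(methoxymethoxy)benzaldehyde
Conditions: MOMCl (3 equiv), i-Pr2NEt (4 equiv), CH2Cl2, 0 °C → rt
Reagents that add atoms: chloromethyl methyl ether (MOMCl), COCCl
Why: O-alkylation to MOM acetals masks both phenols so the aldehyde stays electrophilic (no phenoxide deactivation) in the base-mediated aldol.

**Step 5**
Reactants: 5, lavandulylated bis-MOM acetophenone; 7, 2,4-bis(methoxymethoxy)benzaldehyde
Product: 8, (E)-1-[6-methoxy-2,4-bis(methoxymethoxy)-3-[(2R)-5-methyl-2-(prop-1-en-2-yl)hex-4-en-1-yl]phenyl]-3-[2,4-bis(methoxymethoxy)phenyl]prop-2-en-1-one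
Conditions: KOH (50% aq, 10 equiv), EtOH, 0 °C → rt, 24–36 h
Reagents that add atoms: none
Why: Claisen–Schmidt (crossed aldol) condensation of the methyl ketone enolate with the non-enolisable aldehyde, with E1cB dehydration giving the thermodynamic E-enone; the lavandulyl stereocentre carries only an unactivated allylic C–H and is untouched by KOH.

**Step 6**
Reactants: 8, tetra-MOM chalcone
Product: 9, kuraridin
Conditions: 3 M aq HCl–MeOH (1:5), rt → 40 °C, stopped at full conversion, NaHCO3 quench
Reagents that add atoms: none
Why: Acid-catalysed acetal cleavage (transacetalisation to dimethoxymethane) frees the four phenols under dilute, methanolic conditions of the kind routinely tolerated by prenylated 2'-hydroxychalcones, without touching the stereocentre or the E-enone.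

**Compound list**
1 | 2',4'-dihydroxy-6'-methoxyacetophenone | CC(=O)c1c(O)cc(O)cc1OC | starting material
2 | 1-(2,4-dihydroxy-3-iodo-6-methoxyphenyl)ethan-1-one | CC(=O)c1c(O)c(I)c(O)cc1OC | intermediate
3 | 1-[3-iodo-6-methoxy-2,4-bis(methoxymethoxy)phenyl]ethan-1-one | CC(=O)c1c(OCOC)c(I)c(OCOC)cc1OC | intermediate
4 | (S)-(+)-lavandulol, (2S)-5-methyl-2-(prop-1-en-2-yl)hex-4-en-1-ol | C=C(C)[C@H](CC=C(C)C)CO | starting material
5 | 1-[6-methoxy-2,4-bis(methoxymethoxy)-3-[(2R)-5-methyl-2-(prop-1-en-2-yl)hex-4-en-1-yl]phenyl]ethan-1-one | C=C(C)[C@H](CC=C(C)C)Cc1c(OCOC)cc(OC)c(C(C)=O)c1OCOC | intermediate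
6 | 2,4-dihydroxybenzaldehyde | O=Cc1ccc(O)cc1O | starting material
7 | 2,4-bis(methoxymethoxy)benzaldehyde | COCOc1ccc(C=O)c(OCOC)c1 | intermediate
8 | (E)-1-[6-methoxy-2,4-bis(methoxymethoxy)-3-[(2R)-5-methyl-2-(prop-1-en-2-yl)hex-4-en-1-yl]phenyl]-3-[2,4-bis(methoxymethoxy)phenyl]prop-2-en-1-one | C=C(C)[C@H](CC=C(C)C)Cc1c(OCOC)cc(OC)c(C(=O)/C=C/c2ccc(OCOC)cc2OCOC)c1OCOC | intermediate
9 | kuraridin | C=C(C)[C@H](CC=C(C)C)Cc1c(O)cc(OC)c(C(=O)/C=C/c2ccc(O)cc2O)c1O | target

**Totals**
Total steps: 6. Longest linear sequence: 5 (1 → 2 → 3 → 5 → 8 → 9).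

**Three steps most likely to fail**
1. Step 3 (proposed new coupling). Risks: slow oxidative addition or radical capture at the di-ortho-substituted nickel centre leading to proto-deiodination, β-hydride elimination, or the 1,2-vinyl-shifted side chain. Fallback (known chemistry): convert 4 to the iodide (I2, PPh3, imidazole), make the alkylzinc (Zn, LiCl, THF) and run a Pd/SPhos Negishi coupling with 3. This is a two-electron transmetalation with no free radical and costs one extra step.
2. Step 1 (iodination regiochemistry). Risks: the 5'-iodide or the 3',5'-di-iodide. Fallback: start from 5-methoxyresorcinol, make the bis-MOM ether, lithiate with n-BuLi at C2 between the two OMOM groups and quench with I2, couple on this symmetric iodide, then install the acetyl group by a second directed lithiation and N-methoxy-N-methylacetamide. Regiochemistry is then fixed by symmetry, at the cost of one more step.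
3. Step 6 (acid deprotection). Risks: the isopropenyl group cyclising onto a neighbouring phenol to give a chroman, oxa-Michael closure to the flavanone (kurarinone), or flavylium formation from the B-ring 2-OH. Fallback: carry all phenols as TBS ethers, form the enone by LiHMDS aldol addition followed by MsCl/Et3N dehydration, and unmask with AcOH-buffered TBAF, giving an acid-free end game.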